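Remark on the chemistry: the target has no stereocentre. The carbinol centres of 1, 3 and 27 are racemic and are erased by oxidation, and the enol ether 20 is carried as an E/Z mixture. Primed locants refer to chromone B.

## Analysis of the target

The target 31 is a bis-chromone in which chromone A (8-methoxy, 2-isopropyl) is joined through one methylene from its C5 to C2' of chromone B, which carries a free hydroxyl at C7' and a 2-oxopropyl arm at C5'. There is no stereocentre, so the problem is one of connectivity and substitution pattern only. The benzene ring of chromone A is 1,2,3,4-tetrasubstituted (C4a, C5, C8 and C8a are contiguous). That of chromone B is 1,2,3,5-tetrasubstituted, with the acyl-bearing C4a' flanked by the C5' arm and the C8a' oxygen, and simple electrophilic substitution of a phenol delivers neither pattern cleanly. The sensitive points are the methyl ketone of the C5' arm (peri to C4' and prone to aldol-type ring closure with an enolizable acyl group on C4a'), the acidic bridging CH2 (benzylic, next to pyranone B and peri to the C4 carbonyl) and the two pyranones, which open with hydroxide or alkoxide; three oxygens (O1', 7'-OH, 8-OMe) must also be told apart. The difficulty lies in building the arene of chromone B with its acyl group, its carbon arm and two differentiated meta oxygens, and in forming the C2'-C3' bond beside the acidic methylene. The strategy rests on the meta relationship of the oxygens at C7' and C8a', with C4a' between C8a' and C5', which is the array formed when a 1,1-dialkoxy-3-silyloxy diene adds across an ynone whose β-carbon carries the future C5' arm.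

## Retrosynthetic reasoning

31 from 30: the last operation is hydrogenolysis of the benzyl ether on O7'. Benzyl is chosen because it survives the strong base, oxidant and acid of the endgame and leaves under neutral conditions that do not touch the pyranones or the ketone.

30 from 28 by way of 29: the O1'-C2' bond is cut. An ortho-hydroxyaryl 1,3-diketone closes to the pyranone under acid, and the same acid later removes the dioxolane. The ketal must stay on until the pyranone exists, because a free methyl ketone beside the nucleophilic diketone enol would invite carbocyclization at C3'.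

28 from 14 and 25 by way of 27: the C2'-C3' bond is cut at the aldehyde oxidation level, not the ester level. An ester of the arylacetic acid of chromone A would be a stronger carbon acid than the methyl ketone 14, so a base-mediated condensation would stall in proton transfer and self-condensation. A preformed lithium enolate adds to the aldehyde 25 much faster than it deprotonates it, and oxidation of 27 then gives the same diketone 28.

14 from 10 by way of 13, 12 and 11: these are adjustments around a fixed skeleton. The methallyl group of 10 is the latent acetonyl arm (oxidative cleavage to 13, then ketalization of the aliphatic ketone only). The methyl ether on the future O1' is removed by a chelation-controlled dealkylation (11 to 12), which distinguishes it from the benzyl ether on O7'. A stronger, non-chelating Lewis acid is avoided at this point, since it would also attack the benzyl ether and activate the ketone towards the neighbouring alkene.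

10 from 7 and 4 by way of 8 and 9: this is the key disconnection, cutting C8a'-C4a' and C6'-C5'. The diene 7 supplies C6', C7', C8' and C8a' with both oxygens in place; the ynone 4 supplies C4a', C5', the acetyl group (C4', C3') and the masked arm. The cut is made here because the ring then closes with every substituent placed by the construction, so no regiochemical substitution of an existing arene is needed. The forward reaction must control regiochemistry and aromatize by loss of methanol from the ketal carbon only.

4 from 1 and 2 by way of 3, and 7 from 5 by way of 6: the ynone comes from allylation of the terminal alkyne 1 with 2 and oxidation of 3. The diene comes from C-acylation of the ketene acetal 5 and silylation of 6. Each precursor needs two steps, so the risk is concentrated in the cycloaddition.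

25 from 18 and 15: the aldehyde 25 is released from the acetal 24. The pyranone of chromone A in 24 is cut at O1-C2, back to the ortho-oxygenated aryl ynone 23/22. The ynone 22 is cut at C4-C4a into the aryllithium 21 (from bromide 20) and the N-methoxy-N-methylamide 17 (from 15 by way of 16). The bromide 18 already carries bromine, hydroxyl and methoxyl on the carbons that become C4a, C8a and C8, and its formyl carbon becomes the bridging CH2. Homologation of 19 to the enol ether 20 adds the carbon that becomes C2'.

## Alternatives that were turned down

Alternative 1: the carbocycle of chromone B is assembled from pentane-2,4-dione A3 and 6-methyl-5,6-dihydro-2H-pyran-2-one A2.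
- Key step: under alkoxide base, A3 adds through its central carbon to the β-carbon of the lactone A2 (C4a'-C5'). One acetyl methyl then attacks the lactone carbonyl of A2 (C8'-C7') to give 4-acetyl-5-(2-hydroxypropyl)cyclohexane-1,3-dione A1. A1 must later be dehydrogenated to 1-[2,4-dihydroxy-6-(2-hydroxypropyl)phenyl]ethanone A4.
- For: the materials are cheap, there is no moisture-sensitive diene, and the route to the arene is about three steps shorter on paper. The arm arrives as a secondary alcohol, a naturally masked acetonyl group that avoids both ketalization and the handling of a 1,5-diketone. On these points it is stronger than the chosen route.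
- Against: after the conjugate addition the most acidic site is the doubly activated central carbon, whose stabilized anion resists the required enolization of a terminal methyl, and alkoxide can deacetylate instead. A1 is one oxidation level below the arene, and dehydrogenation of a 4-acylcyclohexane-1,3-dione needs halogen or metal oxidants at elevated temperature in the presence of a free secondary alcohol. The two ring oxygens of A4 emerge unprotected and must be differentiated by hydrogen bonding alone.
- Comparison: the chosen cycloaddition delivers the arene at the right oxidation level in one operation, with O8a' and O7' already different (methyl ether against silyl ether), at the cost of a longer sequence.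

Alternative 2: the pyranone of chromone A is cut at C2-C3.
- Key step: the acylphosphorane 6-methoxy-3-(prop-2-en-1-yl)-2-[2-(triphenyl-λ5-phosphanylidene)acetyl]phenyl 2-methylpropanoate A6 undergoes intramolecular Wittig olefination of its own ester carbonyl to give 5-allyl-8-methoxy-2-isopropylchromen-4-one A5.
- For: the ring closure is neutral and regiospecific, with no five-membered competitor. The allyl group of A5 can be cut to the two-carbon arm under neutral oxidative conditions. That is gentler than the acid steps used here for chromone A, and on this point the alternative is stronger.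
- Against: it addresses the easier heterocycle and leaves the substitution pattern of ring B unsolved. A6 requires α-halogenation of an electron-rich aryl methyl ketone that carries an allyl group, and its 1,2,3,4-tetrasubstituted arene is itself not trivially available. Olefination of a hindered isobutyrate carbonyl needs prolonged heating. A5 must still be joined to ring B through the same C2'-C3' chemistry.
- Comparison: the chosen route reaches chromone A in five steps from a commercial bromophenol, with the acyl position fixed by the bromine, and spends its key step on the harder ring.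

Alternative 3: the pyranone of chromone B is cut into three components.
- Key step: 5-(benzyloxy)-2-iodo-3-[(2-methyl-1,3-dioxolan-2-yl)methyl]phenol A8, carbon monoxide A10 and 8-methoxy-2-(propan-2-yl)-5-(prop-2-yn-1-yl)-4H-chromen-4-one A9 combine under palladium catalysis with a secondary amine. The bonds C4a'-C4', C4'-C3' and O1'-C2' form in one flask to give the protected target A7, which is identical with 29.
- For: it is the most convergent plan. It needs no diketone, no aldol and no oxidation, and its endgame is shorter than the one chosen here. On convergence it is clearly stronger.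
- Against: the propargylic CH2 of A9 is benzylic and peri to a carbonyl, so the amine base is expected to isomerize the terminal alkyne to an allene. Oxidative addition into A8 is hindered by two ortho substituents, and insertion of A10 must outrun direct alkynylation, which leads to benzofurans. Six-membered closure must also beat five-membered closure. A8 itself demands iodination at the most hindered position of a resorcinol derivative, so the regiochemical problem of ring B is moved, not solved.
- Comparison: the chosen route places all four substituents of ring B by cycloaddition and joins the halves by two well-understood steps, accepting a longer linear sequence.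

Key step: step 5

## Route

Step 1
Reactants: 1 but-3-yn-2-ol (racemic); 2 3-bromo-2-methylprop-1-ene
Product: 3 6-methylhept-6-en-3-yn-2-ol (racemic)
Conditions: CuI (10 mol %), K2CO3, n-Bu4NBr (cat.), DMF, rt
Reagents that add atoms: none
Why: Copper-catalysed allylation of a terminal alkyne: the copper acetylide formed under carbonate displaces bromide from 2. Both allyl termini of 2 lead to the same skipped enyne, and the mild base leaves the free hydroxyl and the doubly activated methylene alone.

Step 2
Reactants: 3 6-methylhept-6-en-3-yn-2-ol
Product: 4 6-methylhept-6-en-3-yn-2-one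
Conditions: MnO2 (activated, excess), CH2Cl2, rt
Reagents that add atoms: none
Why: Oxidation of a propargylic alcohol with activated MnO2 under neutral heterogeneous conditions. The absence of base keeps the C5 methylene from prototropic isomerization to an allene.

Step 3
Reactants: 5 1,1-dimethoxyethene
Product: 6 4,4-dimethoxybut-3-en-2-one
Conditions: AcCl, pyridine, Et2O, 0 °C → rt
Reagents that add atoms: acetyl chloride, CC(=O)Cl
Why: C-Acylation of a ketene acetal: the nucleophilic CH2 carbon of 5 attacks the acylpyridinium ion, and pyridine removes the now acidic proton to give the push-pull enone.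

Step 4
Reactants: 6 4,4-dimethoxybut-3-en-2-one
Product: 7 1,1-dimethoxy-3-(trimethylsilyloxy)buta-1,3-diene
Conditions: TMSOTf, Et3N, Et2O, 0 °C
Reagents that add atoms: trimethylsilyl trifluoromethanesulfonate, C[Si](C)(C)OS(=O)(=O)C(F)(F)F
Why: Silyl enol ether formation by soft enolization: O-silylation of the carbonyl and loss of a proton from the methyl group, the only enolizable position, give the 2-silyloxy diene.

Step 5
Reactants: 7 1,1-dimethoxy-3-(trimethylsilyloxy)buta-1,3-diene; 4 6-methylhept-6-en-3-yn-2-one
Product: 10 1-[4-hydroxy-2-methoxy-6-(2-methylprop-2-enyl)phenyl]ethanone, via cyclohexadiene cycloadduct 8 (not isolated), via aryl trimethylsilyl ether 9 (not isolated)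
Conditions: toluene, 90 °C, sealed tube; then 1 M HCl, THF, 0 °C → rt
Reagents that add atoms: none
Why: This is a Diels-Alder benzannulation: the diene 7, raised in energy by three oxygen donors, adds across the acetyl-activated triple bond of 4 in a (4+2) cycloaddition that is probably asynchronous. The CH2 terminus of 7 carries the largest HOMO coefficient and bonds to the ynone β-carbon (C6'-C5'), so the ketene acetal carbon bonds to the α-carbon (C8a'-C4a'); a stepwise Michael-first pathway would lead to the same connectivity. The cycloadduct 8 holds a ketal carbon opposite a ring CH2, and 1,4-elimination of methanol aromatizes it to 9; dilute acid then cleaves the silyl ether to give 10. The closest known reaction type is the thermal cycloaddition of 1,1-dialkoxy-3-silyloxybutadienes with acetylenic ketones and esters to give resorcinol monoethers. The benzene ring is closed as a six-membered carbocycle by intermolecular cycloaddition that forms two carbon-carbon bonds, and no stereocentre is created. The step needs regioselectivity, which the matched polarity of the two partners secures. It needs chemoselectivity, which follows because only the conjugated triple bond is electron-poor while the isolated 1,1-disubstituted alkene is inert to an electron-rich diene. It also needs a single direction of aromatization, which is fixed because only the ketal carbon bears leaving groups, so C8a' keeps one methoxyl and C7' keeps its oxygen as the silyl ether.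

Step 6
Reactants: 10 1-[4-hydroxy-2-methoxy-6-(2-methylprop-2-enyl)phenyl]ethanone
Product: 11 1-[4-(benzyloxy)-2-methoxy-6-(2-methylprop-2-enyl)phenyl]ethanone
Conditions: BnBr, K2CO3, acetone, reflux
Reagents that add atoms: benzyl bromide, BrCc1ccccc1
Why: Williamson ether synthesis on the only free phenol; carbonate is too weak to enolize the ketone or move the alkene.

Step 7
Reactants: 11 1-[4-(benzyloxy)-2-methoxy-6-(2-methylprop-2-enyl)phenyl]ethanone
Product: 12 1-[4-(benzyloxy)-2-hydroxy-6-(2-methylprop-2-enyl)phenyl]ethanone
Conditions: MgI2·OEt2, toluene/Et2O, 60 °C; then H2O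
Reagents that add atoms: none
Why: Chelation-controlled nucleophilic dealkylation: magnesium binds between the ketone oxygen and the ortho methoxy oxygen, and iodide removes the methyl group by SN2. The benzyl ether para to the ketone cannot chelate and is kept. This mild Lewis acid is preferred to BCl3, which would also cleave the benzyl ether and could drive the methallyl alkene onto the activated ketone.

Step 8
Reactants: 12 1-[4-(benzyloxy)-2-hydroxy-6-(2-methylprop-2-enyl)phenyl]ethanone
Product: 13 1-[2-acetyl-5-(benzyloxy)-3-hydroxyphenyl]propan-2-one
Conditions: OsO4 (2 mol %), NaIO4, 2,6-lutidine, dioxane/H2O, rt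
Reagents that add atoms: sodium periodate, [Na+].[O-]I(=O)(=O)=O
Why: Lemieux-Johnson oxidation: catalytic dihydroxylation of the electron-rich 1,1-disubstituted alkene and periodate cleavage of the diol give the methyl ketone. The 2,6-lutidine keeps the medium near neutral so that the 1,5-diketone does not close by intramolecular aldol condensation.

Step 9
Reactants: 13 1-[2-acetyl-5-(benzyloxy)-3-hydroxyphenyl]propan-2-one
Product: 14 1-[4-(benzyloxy)-2-hydroxy-6-[(2-methyl-1,3-dioxolan-2-yl)methyl]phenyl]ethanone
Conditions: TMSOCH2CH2OTMS, TMSOTf (5 mol %), CH2Cl2, −78 → −20 °C; then pyridine, aq. NaHCO3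
Reagents that add atoms: 1,2-bis(trimethylsilyloxy)ethane, C[Si](C)(C)OCCO[Si](C)(C)C
Why: Ketalization with a bis-silylated diol under silyl triflate catalysis. The unhindered aliphatic ketone reacts, whereas the aryl ketone is flanked by two ortho substituents and hydrogen-bonded to the phenol; the low temperature suppresses enolization and aldol closure.

Step 10
Reactants: 15 3-methylbut-1-yne
Product: 17 N-methoxy-N,4-dimethylpent-2-ynamide, via lithium acetylide 16 (not isolated)
Conditions: n-BuLi, THF, −78 °C; then ClC(O)N(OMe)Me, −78 → 0 °C
Reagents that add atoms: N-methoxy-N-methylcarbamoyl chloride, CON(C)C(Cl)=O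
Why: Acylation of a lithium acetylide by nucleophilic substitution at a carbamoyl chloride; the reaction stops at the amide because the product is far less electrophilic than the chloride.

Step 11
Reactants: 18 2-bromo-3-hydroxy-4-methoxybenzaldehyde
Product: 19 2-bromo-4-methoxy-3-(methoxymethoxy)benzaldehyde
Conditions: MOMCl, i-Pr2NEt, CH2Cl2, 0 °C → rt
Reagents that add atoms: chloromethyl methyl ether, COCCl
Why: O-Alkylation of the phenol to a methoxymethyl acetal, a group that tolerates organolithium reagents and is removed by the acid of step 14.

Step 12
Reactants: 19 2-bromo-4-methoxy-3-(methoxymethoxy)benzaldehyde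
Product: 20 2-bromo-4-methoxy-1-(2-methoxyethenyl)-3-(methoxymethoxy)benzene (E/Z mixture)
Conditions: Ph3P(CH2OMe)Cl, KOtBu, THF, 0 °C → rt
Reagents that add atoms: (methoxymethyl)triphenylphosphonium chloride, COC[P+](c1ccccc1)(c1ccccc1)c1ccccc1.[Cl-]
Why: Wittig reaction with the methoxymethylidene ylide, a one-carbon homologation that leaves the future arylacetaldehyde masked as an enol ether; the alkene geometry is irrelevant.

Step 13
Reactants: 20 2-bromo-4-methoxy-1-(2-methoxyethenyl)-3-(methoxymethoxy)benzene; 17 N-methoxy-N,4-dimethylpent-2-ynamide
Product: 22 1-[3-methoxy-6-(2-methoxyethenyl)-2-(methoxymethoxy)phenyl]-4-methylpent-2-yn-1-one (E/Z mixture), via aryllithium 21 (not isolated)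
Conditions: n-BuLi, THF, −78 °C; then 17, −78 → −40 °C; then AcOH
Reagents that add atoms: none
Why: Bromine-lithium exchange followed by a Weinreb ketone synthesis: the aryllithium adds once to the N-methoxy-N-methylamide, and the lithium chelate holds the tetrahedral adduct until the acidic quench. Exchange at −78 °C is faster than any deprotonation of the enol ether.

Step 14
Reactants: 22 1-[3-methoxy-6-(2-methoxyethenyl)-2-(methoxymethoxy)phenyl]-4-methylpent-2-yn-1-one
Product: 24 5-(2,2-dimethoxyethyl)-8-methoxy-2-(propan-2-yl)-4H-chromen-4-one, via ortho-hydroxyaryl ynone acetal 23 (not isolated)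
Conditions: HCl (1.25 M in MeOH), 0 → 40 °C
Reagents that add atoms: methanol, CO
Why: Acid-catalysed cascade: methanolysis of the methoxymethyl acetal, Markovnikov addition of methanol to the enol ether, and 6-endo oxa-Michael cyclization of the freed phenol onto the acid-activated ynone. Acid favours the six-membered pyranone over five-membered closure, and any β-methoxy or β-chloro enone formed on the way converges on the same chromone by addition-elimination.

Step 15
Reactants: 24 5-(2,2-dimethoxyethyl)-8-methoxy-2-(propan-2-yl)-4H-chromen-4-one
Product: 25 2-[8-methoxy-4-oxo-2-(propan-2-yl)-4H-chromen-5-yl]acetaldehyde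
Conditions: 2 M aq. HCl, THF, 0 °C → rt; used at once
Reagents that add atoms: water, O
Why: Acetal hydrolysis under mild aqueous acid; the aldehyde is taken on without storage because its methylene is acidic and it lies peri to the pyranone.

Step 16
Reactants: 14 1-[4-(benzyloxy)-2-hydroxy-6-[(2-methyl-1,3-dioxolan-2-yl)methyl]phenyl]ethanone; 25 2-[8-methoxy-4-oxo-2-(propan-2-yl)-4H-chromen-5-yl]acetaldehyde
Product: 27 5-{4-[4-(benzyloxy)-2-hydroxy-6-[(2-methyl-1,3-dioxolan-2-yl)methyl]phenyl]-2-hydroxy-4-oxobutyl}-8-methoxy-2-(propan-2-yl)-4H-chromen-4-one (racemic), via dilithium phenoxide enolate 26 (not isolated)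
Conditions: LiN(iPr)2 (2.05 equiv), THF, −78 °C; then 25, −78 °C; then AcOH
Reagents that add atoms: none
Why: Directed aldol addition of a preformed lithium enolate: two equivalents of amide base give the phenoxide-enolate of 14, which adds to the aldehyde at −78 °C faster than it deprotonates it. The new carbinol centre is racemic and is removed in step 17.

Step 17
Reactants: 27 5-{4-[4-(benzyloxy)-2-hydroxy-6-[(2-methyl-1,3-dioxolan-2-yl)methyl]phenyl]-2-hydroxy-4-oxobutyl}-8-methoxy-2-(propan-2-yl)-4H-chromen-4-one
Product: 28 1-[4-(benzyloxy)-2-hydroxy-6-[(2-methyl-1,3-dioxolan-2-yl)methyl]phenyl]-4-[8-methoxy-4-oxo-2-(propan-2-yl)-4H-chromen-5-yl]butane-1,3-dione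
Conditions: Dess-Martin periodinane (1.1 equiv), CH2Cl2, 0 °C → rt
Reagents that add atoms: none
Why: Dess-Martin oxidation of a β-hydroxy ketone to the 1,3-diketone; a slight excess at low temperature avoids further oxidation of the active methylene, and the hydrogen-bonded phenol is not attacked.

Step 18
Reactants: 28 1-[4-(benzyloxy)-2-hydroxy-6-[(2-methyl-1,3-dioxolan-2-yl)methyl]phenyl]-4-[8-methoxy-4-oxo-2-(propan-2-yl)-4H-chromen-5-yl]butane-1,3-dione
Product: 30 7-(benzyloxy)-2-{[8-methoxy-4-oxo-2-(propan-2-yl)-4H-chromen-5-yl]methyl}-5-(2-oxopropyl)-4H-chromen-4-one, via ketal-protected bischromone 29 (not isolated)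
Conditions: TsOH·H2O (cat.), toluene, 60 °C; then 2 M aq. HCl, THF, rt
Reagents that add atoms: water, O
Why: Acid-catalysed cyclodehydration of an ortho-hydroxyaryl 1,3-diketone, the closing stage of a Baker-Venkataraman-type chromone synthesis: the phenol adds to the C2' carbonyl (6-exo-trig) and water is lost. The dioxolane is hydrolysed only afterwards, so the free methyl ketone never coexists with the nucleophilic diketone enol.

Step 19
Reactants: 30 7-(benzyloxy)-2-{[8-methoxy-4-oxo-2-(propan-2-yl)-4H-chromen-5-yl]methyl}-5-(2-oxopropyl)-4H-chromen-4-one
Product: 31 7-hydroxy-2-{[8-methoxy-4-oxo-2-(propan-2-yl)-4H-chromen-5-yl]methyl}-5-(2-oxopropyl)-4H-chromen-4-one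
Conditions: H2 (1 atm), Pd/C (10 wt %), EtOAc, rt
Reagents that add atoms: none
Why: Catalytic hydrogenolysis of the aryl benzyl ether; the pyranone double bonds and the ketone are not reduced at ambient pressure and temperature.

## Compound list

1 | but-3-yn-2-ol (racemic) | CC(O)C#C | starting material
2 | 3-bromo-2-methylprop-1-ene | C=C(C)CBr | starting material
3 | 6-methylhept-6-en-3-yn-2-ol (racemic) | CC(O)C#CCC(C)=C | intermediate
4 | 6-methylhept-6-en-3-yn-2-one | CC(=O)C#CCC(C)=C | intermediate
5 | 1,1-dimethoxyethene | C=C(OC)OC | starting material
6 | 4,4-dimethoxybut-3-en-2-one | CC(=O)C=C(OC)OC | intermediate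
7 | 1,1-dimethoxy-3-(trimethylsilyloxy)buta-1,3-diene | COC(OC)=CC(=C)O[Si](C)(C)C | intermediate
8 | 1-[6,6-dimethoxy-2-(2-methylprop-2-enyl)-4-(trimethylsilyloxy)cyclohexa-1,4-dien-1-yl]ethanone | CC(=O)C1=C(CC(C)=C)CC(O[Si](C)(C)C)=CC1(OC)OC | intermediate
9 | 1-[2-methoxy-6-(2-methylprop-2-enyl)-4-(trimethylsilyloxy)phenyl]ethanone | CC(=O)c1c(CC(C)=C)cc(O[Si](C)(C)C)cc1OC | intermediate
10 | 1-[4-hydroxy-2-methoxy-6-(2-methylprop-2-enyl)phenyl]ethanone | CC(=O)c1c(CC(C)=C)cc(O)cc1OC | intermediate
11 | 1-[4-(benzyloxy)-2-methoxy-6-(2-methylprop-2-enyl)phenyl]ethanone | CC(=O)c1c(CC(C)=C)cc(OCc2ccccc2)cc1OC | intermediate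
12 | 1-[4-(benzyloxy)-2-hydroxy-6-(2-methylprop-2-enyl)phenyl]ethanone | CC(=O)c1c(CC(C)=C)cc(OCc2ccccc2)cc1O | intermediate
13 | 1-[2-acetyl-5-(benzyloxy)-3-hydroxyphenyl]propan-2-one | CC(=O)Cc1cc(OCc2ccccc2)cc(O)c1C(C)=O | intermediate
14 | 1-[4-(benzyloxy)-2-hydroxy-6-[(2-methyl-1,3-dioxolan-2-yl)methyl]phenyl]ethanone | CC(=O)c1c(CC2(C)OCCO2)cc(OCc2ccccc2)cc1O | intermediate
15 | 3-methylbut-1-yne | CC(C)C#C | starting material
16 | (3-methylbut-1-yn-1-yl)lithium | [Li]C#CC(C)C | intermediate
17 | N-methoxy-N,4-dimethylpent-2-ynamide | CC(C)C#CC(=O)N(C)OC | intermediate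
18 | 2-bromo-3-hydroxy-4-methoxybenzaldehyde | COc1ccc(C=O)c(Br)c1O | starting material
19 | 2-bromo-4-methoxy-3-(methoxymethoxy)benzaldehyde | COCOc1c(OC)ccc(C=O)c1Br | intermediate
20 | 2-bromo-4-methoxy-1-(2-methoxyethenyl)-3-(methoxymethoxy)benzene (E/Z mixture) | COC=Cc1ccc(OC)c(OCOC)c1Br | intermediate
21 | [3-methoxy-6-(2-methoxyethenyl)-2-(methoxymethoxy)phenyl]lithium (E/Z mixture) | [Li]c1c(C=COC)ccc(OC)c1OCOC | intermediate
22 | 1-[3-methoxy-6-(2-methoxyethenyl)-2-(methoxymethoxy)phenyl]-4-methylpent-2-yn-1-one (E/Z mixture) | COC=Cc1ccc(OC)c(OCOC)c1C(=O)C#CC(C)C | intermediate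
23 | 1-[6-(2,2-dimethoxyethyl)-2-hydroxy-3-methoxyphenyl]-4-methylpent-2-yn-1-one | COC(OC)Cc1ccc(OC)c(O)c1C(=O)C#CC(C)C | intermediate
24 | 5-(2,2-dimethoxyethyl)-8-methoxy-2-(propan-2-yl)-4H-chromen-4-one | COC(OC)Cc1ccc(OC)c2oc(C(C)C)cc(=O)c12 | intermediate
25 | 2-[8-methoxy-4-oxo-2-(propan-2-yl)-4H-chromen-5-yl]acetaldehyde | O=CCc1ccc(OC)c2oc(C(C)C)cc(=O)c12 | intermediate
26 | dilithium phenoxide enolate of 14 (lithium 5-(benzyloxy)-2-[1-(lithiooxy)ethenyl]-3-[(2-methyl-1,3-dioxolan-2-yl)methyl]phenolate) | [Li]OC(=C)c1c(CC2(C)OCCO2)cc(OCc2ccccc2)cc1O[Li] | intermediate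
27 | 5-{4-[4-(benzyloxy)-2-hydroxy-6-[(2-methyl-1,3-dioxolan-2-yl)methyl]phenyl]-2-hydroxy-4-oxobutyl}-8-methoxy-2-(propan-2-yl)-4H-chromen-4-one (racemic) | COc1ccc(CC(O)CC(=O)c2c(CC3(C)OCCO3)cc(OCc3ccccc3)cc2O)c2c(=O)cc(C(C)C)oc12 | intermediate
28 | 1-[4-(benzyloxy)-2-hydroxy-6-[(2-methyl-1,3-dioxolan-2-yl)methyl]phenyl]-4-[8-methoxy-4-oxo-2-(propan-2-yl)-4H-chromen-5-yl]butane-1,3-dione | COc1ccc(CC(=O)CC(=O)c2c(CC3(C)OCCO3)cc(OCc3ccccc3)cc2O)c2c(=O)cc(C(C)C)oc12 | intermediate
29 | 7-(benzyloxy)-2-{[8-methoxy-4-oxo-2-(propan-2-yl)-4H-chromen-5-yl]methyl}-5-[(2-methyl-1,3-dioxolan-2-yl)methyl]-4H-chromen-4-one | COc1ccc(Cc2cc(=O)c3c(CC4(C)OCCO4)cc(OCc4ccccc4)cc3o2)c2c(=O)cc(C(C)C)oc12 | intermediate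
30 | 7-(benzyloxy)-2-{[8-methoxy-4-oxo-2-(propan-2-yl)-4H-chromen-5-yl]methyl}-5-(2-oxopropyl)-4H-chromen-4-one | COc1ccc(Cc2cc(=O)c3c(CC(C)=O)cc(OCc4ccccc4)cc3o2)c2c(=O)cc(C(C)C)oc12 | intermediate
31 | 7-hydroxy-2-{[8-methoxy-4-oxo-2-(propan-2-yl)-4H-chromen-5-yl]methyl}-5-(2-oxopropyl)-4H-chromen-4-one | COc1ccc(Cc2cc(=O)c3c(CC(C)=O)cc(O)cc3o2)c2c(=O)cc(C(C)C)oc12 | target

## Step count and least certain steps

Total: 19 steps. Longest linear sequence: 11 steps (1, 2, 5, 6, 7, 8, 9, 16, 17, 18, 19). The diene branch through steps 3 and 4 is equally long, the chromone A branch (steps 11 to 15, then 16 to 19) has 9 steps, and step 10 prepares the amide 17.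

Step 5 (key step). The most likely failure is that cycloaddition to a β-alkyl ynone is slow at temperatures the partners tolerate, so that prototropic isomerization of the skipped enynone and hydrolysis or oligomerization of the diene overtake ring formation. The fallback is an anionic annulation that sets out from 4 and comes back at 12. The sodium enolate of dimethyl 3-oxopentanedioate (NaH, THF) adds to the β-carbon of 4, and Dieckmann-type attack of the ynone α-carbon on the distal ester gives methyl 3-acetyl-4,6-dihydroxy-2-(2-methylprop-2-enyl)benzoate F1. Saponification with aqueous LiOH and decarboxylation of the resulting 2,4-dihydroxybenzoic acid on acidification and warming give 1-[2,4-dihydroxy-6-(2-methylprop-2-enyl)phenyl]ethanone F2. Benzylation with one equivalent of benzyl bromide and K2CO3 in acetone occurs at the hydroxyl that is not hydrogen-bonded to the ketone and returns to 12, bypassing steps 5 to 7.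

Step 7. The most likely failure is Lewis-acid activation of the chelated aryl ketone towards attack by the neighbouring methallyl alkene (carbonyl-ene or Prins-type ring closure), or addition of hydrogen iodide across the alkene at work-up, in competition with ether cleavage. The fallback sets out from 11 and comes back at 13 by changing the order of events. Lemieux-Johnson cleavage of 11 (OsO4 cat., NaIO4, 2,6-lutidine) gives 1-[2-acetyl-5-(benzyloxy)-3-methoxyphenyl]propan-2-one F3, which has no π-nucleophile. The same chelation-controlled demethylation with MgI2·OEt2 then gives 13 directly.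

Step 14. The most likely failure is capture of the oxocarbenium ion, which is in equilibrium with the dimethyl acetal, by C3 of the newly formed pyranone (a peri six-membered ring closure); five-membered closure of the ynone phenol is a second possibility. The fallback sets out from 19 and comes back at 25 without exposing any acetal or aldehyde to acid. Wittig methylenation of 19 (Ph3PCH3Br, KOtBu) gives 2-bromo-1-ethenyl-4-methoxy-3-(methoxymethoxy)benzene F4. Bromine-lithium exchange and acylation with 17 give 1-[6-ethenyl-3-methoxy-2-(methoxymethoxy)phenyl]-4-methylpent-2-yn-1-one F5. Methanolic HCl gives 5-ethenyl-8-methoxy-2-(propan-2-yl)-4H-chromen-4-one F6. Hydroboration with 9-BBN and oxidation with NaBO3 give 5-(2-hydroxyethyl)-8-methoxy-2-(propan-2-yl)-4H-chromen-4-one F7, and Dess-Martin oxidation of F7 gives 25.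

Step 16. The most likely failure is proton transfer from the acidic methylene of 25 to the enolate, leading to enolization and self-condensation of the aldehyde instead of carbonyl addition; retro-aldol cleavage on warming is a further risk. The fallback sets out from 14 and comes back at 27 by a Mukaiyama aldol reaction, which replaces the basic enolate by a neutral enol silane. TMSOTf and Et3N convert 14 into {1-[4-(benzyloxy)-6-[(2-methyl-1,3-dioxolan-2-yl)methyl]-2-(trimethylsilyloxy)phenyl]ethenyl}oxy(trimethyl)silane F8. Addition of F8 to 25 with BF3·OEt2 in CH2Cl2 at −78 °C, followed by a mildly acidic aqueous work-up that removes the silyl groups, gives 27.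

## Further compounds

F1 | step 5 | methyl 3-acetyl-4,6-dihydroxy-2-(2-methylprop-2-enyl)benzoate | COC(=O)c1c(O)cc(O)c(C(C)=O)c1CC(C)=C
F2 | step 5 | 1-[2,4-dihydroxy-6-(2-methylprop-2-enyl)phenyl]ethanone | CC(=O)c1c(CC(C)=C)cc(O)cc1O
F3 | step 7 | 1-[2-acetyl-5-(benzyloxy)-3-methoxyphenyl]propan-2-one | CC(=O)Cc1cc(OCc2ccccc2)cc(OC)c1C(C)=O
F4 | step 14 | 2-bromo-1-ethenyl-4-methoxy-3-(methoxymethoxy)benzene | C=Cc1ccc(OC)c(OCOC)c1Br
F5 | step 14 | 1-[6-ethenyl-3-methoxy-2-(methoxymethoxy)phenyl]-4-methylpent-2-yn-1-one | C=Cc1ccc(OC)c(OCOC)c1C(=O)C#CC(C)C
F6 | step 14 | 5-ethenyl-8-methoxy-2-(propan-2-yl)-4H-chromen-4-one | C=Cc1ccc(OC)c2oc(C(C)C)cc(=O)c12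
F7 | step 14 | 5-(2-hydroxyethyl)-8-methoxy-2-(propan-2-yl)-4H-chromen-4-one | OCCc1ccc(OC)c2oc(C(C)C)cc(=O)c12
F8 | step 16 | {1-[4-(benzyloxy)-6-[(2-methyl-1,3-dioxolan-2-yl)methyl]-2-(trimethylsilyloxy)phenyl]ethenyl}oxy(trimethyl)silane | C=C(O[Si](C)(C)C)c1c(CC2(C)OCCO2)cc(OCc2ccccc2)cc1O[Si](C)(C)C
A1 | alternative 1 | 4-acetyl-5-(2-hydroxypropyl)cyclohexane-1,3-dione (diastereomer mixture) | CC(O)CC1CC(=O)CC(=O)C1C(C)=O
A2 | alternative 1 | 6-methyl-5,6-dihydro-2H-pyran-2-one | CC1CC=CC(=O)O1
A3 | alternative 1 | pentane-2,4-dione | CC(=O)CC(C)=O
A4 | alternative 1 | 1-[2,4-dihydroxy-6-(2-hydroxypropyl)phenyl]ethanone | CC(O)Cc1cc(O)cc(O)c1C(C)=O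
A5 | alternative 2 | 5-allyl-8-methoxy-2-isopropylchromen-4-one | C=CCc1ccc(OC)c2oc(C(C)C)cc(=O)c12
A6 | alternative 2 | 6-methoxy-3-(prop-2-en-1-yl)-2-[2-(triphenyl-λ5-phosphanylidene)acetyl]phenyl 2-methylpropanoate | C=CCc1ccc(OC)c(OC(=O)C(C)C)c1C(=O)C=P(c1ccccc1)(c1ccccc1)c1ccccc1
A7 | alternative 3 | 7-(benzyloxy)-2-{[8-methoxy-4-oxo-2-(propan-2-yl)-4H-chromen-5-yl]methyl}-5-[(2-methyl-1,3-dioxolan-2-yl)methyl]-4H-chromen-4-one (identical with 29) | COc1ccc(Cc2cc(=O)c3c(CC4(C)OCCO4)cc(OCc4ccccc4)cc3o2)c2c(=O)cc(C(C)C)oc12
A8 | alternative 3 | 5-(benzyloxy)-2-iodo-3-[(2-methyl-1,3-dioxolan-2-yl)methyl]phenol | CC1(Cc2cc(OCc3ccccc3)cc(O)c2I)OCCO1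
A9 | alternative 3 | 8-methoxy-2-(propan-2-yl)-5-(prop-2-yn-1-yl)-4H-chromen-4-one | C#CCc1ccc(OC)c2oc(C(C)C)cc(=O)c12
A10 | alternative 3 | carbon monoxide | [C-]#[O+]
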